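**Plan**

- Cuts (lignan numbering: C7 benzylic, C8 central, C9 the CH2O carbon of each C3 chain): the three aryl–C7 bonds of the guaiacylglycerol units (the outer one, then both inner ones at once), the three C8–O aryl ether bonds, and last the C8–C8′ bond and the two C7–O–C9′ bonds of the furofuran.
- Enabling feature: in each inner unit C8 carries the syringyl ether oxygen and lies between C9H2OH and the carbinol carbon C7, which is an O-aryl glyceraldehyde pattern. The two inner units are exchanged by the C2 axis of the 3,7-dioxabicyclo[3.3.0]octane core, so one bis-aldehyde can accept two identical aryl nucleophiles.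
- Forward order: both tetrahydrofuran rings arise first by oxidative dimerisation of sinapyl alcohol, followed by resolution. Two L-serine-derived glycerates are attached by double Mitsunobu etherification and reduced to the bis-aldehyde, which takes up two aryl groups from a preformed aryltitanium reagent.
- The C7 hydroxyls are then silylated, one guaiacyl phenol is freed, and a D-serine-derived glycerate is carried through the same etherification, reduction and arylation. One global desilylation ends the route; phenols are masked as silyl ethers throughout so that no hydrogenolysis is needed next to the benzylic C–O bonds of the furofuran.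
- Stereochemistry: the core comes from the resolution. C8 (R, R, S) comes from L- and D-serine through retentive diazotisation and Mitsunobu inversion. C7 (S, S, R) comes from Felkin–Anh addition anti to the C8–OAr bond (erythro).

Key step: step 10

Remark: step 1 is not enantioselective, so 2 and 3 are racemates and their SMILES show one enantiomer only to fix the relative configuration.

Remark: the reagent solutions 13 and 14 are not stored; a fresh batch is made by steps 8 and 9 before each of the two additions (steps 10 and 17).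

**Route**

Step 1
Reactants: 1 sinapyl alcohol (two molecules)
Product: 3 (±)-syringaresinol, via bis(quinone methide) 2 (not isolated)
Conditions: FeCl3·6H2O (1.1 equiv per phenol), acetone/H2O, rt
Reagents that add atoms: none
Why: Oxidative phenol coupling, in which the phenoxyl radicals (C5 blocked by OMe) dimerise C8–C8′ and each quinone methide is then trapped by the C9 hydroxyl of the other half in a 5-exo oxa-Michael closure, which should give the cis-fused furofuran with both aryl groups exo as the racemate.

Step 2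
Reactants: 3 (±)-syringaresinol
Product: 4 (7R,7′R,8S,8′S)-syringaresinol
Conditions: preparative HPLC, cellulose tris(3,5-dimethylphenylcarbamate) on silica, hexane/i-PrOH, rt
Reagents that add atoms: none
Why: Chromatographic resolution on a polysaccharide chiral stationary phase is routine for furofuran lignans and fixes the four core stereocentres at once, the fraction to be kept being identified by chiroptical comparison before use.

Step 3
Reactants: 5 L-serine
Product: 7 methyl (S)-2,3-dihydroxypropanoate, via (S)-glyceric acid 6 (not isolated)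
Conditions: NaNO2, aq. H2SO4, 0 °C → rt; evaporate; then MeOH, H2SO4 (cat.), reflux
Reagents that add atoms: water, O; methanol, CO
Why: Diazotisation of the α-amino acid proceeds with net retention through the α-lactone (double inversion), and the Fischer esterification of the crude acid does not touch C2.

Step 4
Reactants: 7 methyl (S)-2,3-dihydroxypropanoate
Product: 8 methyl (S)-3-(tert-butyldiphenylsilyloxy)-2-hydroxypropanoate
Conditions: TBDPSCl (1.05 equiv), imidazole, CH2Cl2, 0 °C
Reagents that add atoms: tert-butyl(chloro)diphenylsilane, CC(C)(C)[Si](Cl)(c1ccccc1)c1ccccc1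
Why: Silylation with the bulky chlorosilane is selective for the primary hydroxyl over the hindered and less nucleophilic α-hydroxy ester hydroxyl.

Step 5
Reactants: 4 (7R,7′R,8S,8′S)-syringaresinol; 8 methyl (S)-3-(tert-butyldiphenylsilyloxy)-2-hydroxypropanoate (2.5 equiv)
Product: 9 bis-ester [4 with each phenolic oxygen carrying an (R)-1-methoxycarbonyl-2-(tert-butyldiphenylsilyloxy)ethyl group]
Conditions: PPh3, DIAD, THF, 0 °C → rt
Reagents that add atoms: none
Why: Twofold Mitsunobu etherification, in which each 2,6-dimethoxyphenol (pKa near 10) displaces the oxyphosphonium group at the carbon α to the ester by SN2 and so inverts C8 from S to R.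

Step 6
Reactants: 9 bis-ester
Product: 10 bis-aldehyde [4 with each phenolic oxygen carrying an (R)-1-formyl-2-(tert-butyldiphenylsilyloxy)ethyl group]
Conditions: i-Bu2AlH (2.4 equiv), toluene/CH2Cl2, −78 °C; MeOH at −78 °C; aq. KNaC4H4O6 (potassium sodium tartrate); used crude the same day
Reagents that add atoms: none
Why: Partial ester reduction, in which the α-aryloxy ester gives a chelate-stabilised aluminium hemiacetal at −78 °C that releases the aldehyde only on work-up, while avoiding base and chromatography protects the labile C8 centre.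

Step 7
Reactants: 11 4-bromo-2-methoxyphenol
Product: 12 (4-bromo-2-methoxyphenoxy)(tert-butyl)dimethylsilane
Conditions: TBSCl, imidazole, DMF, rt
Reagents that add atoms: tert-butyl(chloro)dimethylsilane, CC(C)(C)[Si](C)(C)Cl
Why: Standard phenol silylation, chosen so that the phenol can later be freed by fluoride without hydrogenolysis.

Step 8
Reactants: 12 (4-bromo-2-methoxyphenoxy)(tert-butyl)dimethylsilane
Product: 13 [4-(tert-butyldimethylsilyloxy)-3-methoxyphenyl]magnesium bromide (titrated THF solution)
Conditions: Mg turnings (I2 crystal), THF, 40 °C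
Reagents that add atoms: magnesium, [Mg]
Why: Grignard formation by insertion of magnesium into the aryl C–Br bond, to which the aryl silyl ether and the methoxy group are inert.

Step 9
Reactants: 13 [4-(tert-butyldimethylsilyloxy)-3-methoxyphenyl]magnesium bromide
Product: 14 [4-(tert-butyldimethylsilyloxy)-3-methoxyphenyl]titanium triisopropoxide (THF solution, used the same day)
Conditions: ClTi(OiPr)3 (1.0 equiv), THF, −78 → 0 °C; 1,4-dioxane, settle, cannulate the supernatant from the precipitated MgBrCl
Reagents that add atoms: chlorotitanium triisopropoxide, CC(C)O[Ti](Cl)(OC(C)C)OC(C)C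
Why: Transmetalation of an aryl Grignard reagent with ClTi(OiPr)3 is the standard entry to aryltitanium triisopropoxides, and precipitation of the magnesium halide with dioxane keeps a chelating Lewis acid out of the later additions.

Step 10
Reactants: 10 bis-aldehyde; 14 [4-(tert-butyldimethylsilyloxy)-3-methoxyphenyl]titanium triisopropoxide (4 equiv)
Product: 15 bis-carbinol [both chains (7S,8R)-erythro-1-aryl-2-aryloxy-3-silyloxypropan-1-ol; aryl = 4-(tert-butyldimethylsilyloxy)-3-methoxyphenyl]
Conditions: 14 in THF, −78 °C; add 10 in THF, −78 → 0 °C; aq. NH4Cl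
Reagents that add atoms: none
Why: The aryl group of the weakly basic, weakly Lewis-acidic aryltitanium 14 adds to each formyl carbon through an open transition state and forms the two aryl–C7 bonds (organotitanium carbonyl addition; the closest precedent is aryl Grignard or aryllithium addition to 2-aryloxy aldehydes in 8-O-4′ neolignan synthesis). No ring closes. Each new C7 stereocentre is controlled by the adjacent C8 centre: in the polar Felkin–Anh arrangement the C8–OAr bond is antiperiplanar to the incoming aryl group, which passes the C8 hydrogen and not the CH2OTBDPS group, so the (8R)-aldehyde should give the (7S)-carbinol, the anti or erythro isomer. The step needs non-chelation selectivity and an intact C8: the bulky silyl ether on O9, the poorly basic di-ortho-substituted aryl ether oxygen, the monodentate titanium triisopropoxide centre and the absence of magnesium halide disfavour the five-ring chelate that would lead to threo, and the low basicity of 14 suppresses enolisation and β-elimination of silanolate. The two aldehydes are remote and react independently, so the C2-symmetric bis-erythro product should be the main diastereomer and any erythro/threo isomer is removed by chromatography.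

Step 11
Reactants: 15 bis-carbinol
Product: 16 bis(C7-O-tert-butyldimethylsilyl) ether of 15
Conditions: TBSOTf, 2,6-lutidine (excess), CH2Cl2, −78 → 0 °C
Reagents that add atoms: tert-butyldimethylsilyl trifluoromethanesulfonate, CC(C)(C)[Si](C)(C)OS(=O)(=O)C(F)(F)F
Why: Silyl triflate silylation of hindered secondary alcohols, with excess lutidine and low temperature keeping the acid-sensitive furofuran and the benzylic carbinols from ionising.

Step 12
Reactants: 16 bis(C7-O-tert-butyldimethylsilyl) ether
Product: 17 monophenol [16 lacking one aryl O-silyl group]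
Conditions: TBAF (1.0 equiv), AcOH (1.0 equiv), THF, −20 → 0 °C
Reagents that add atoms: none
Why: Fluoride-mediated desilylation is much faster for aryl than for alkyl silyl ethers because phenoxide is the better leaving group, and as the two aryl silyl ethers are equivalent and independent one equivalent should give a statistical mixture from which the monophenol is separated while recovered 16 and resilylated bisphenol are recycled.

Step 13
Reactants: 18 D-serine
Product: 20 methyl (R)-2,3-dihydroxypropanoate, via (R)-glyceric acid 19 (not isolated)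
Conditions: NaNO2, aq. H2SO4, 0 °C → rt; evaporate; then MeOH, H2SO4 (cat.), reflux
Reagents that add atoms: water, O; methanol, CO
Why: The same retentive diazotisation through the α-lactone and Fischer esterification as in step 3, in the enantiomeric series.

Step 14
Reactants: 20 methyl (R)-2,3-dihydroxypropanoate
Product: 21 methyl (R)-3-(tert-butyldiphenylsilyloxy)-2-hydroxypropanoate
Conditions: TBDPSCl (1.05 equiv), imidazole, CH2Cl2, 0 °C
Reagents that add atoms: tert-butyl(chloro)diphenylsilane, CC(C)(C)[Si](Cl)(c1ccccc1)c1ccccc1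
Why: Selective silylation of the primary hydroxyl, as in step 4.

Step 15
Reactants: 17 monophenol; 21 methyl (R)-3-(tert-butyldiphenylsilyloxy)-2-hydroxypropanoate (1.5 equiv)
Product: 22 aryloxy ester [17 etherified at the free guaiacyl oxygen by an (S)-1-methoxycarbonyl-2-(tert-butyldiphenylsilyloxy)ethyl group]
Conditions: PPh3, DIAD, THF, 0 °C → rt
Reagents that add atoms: none
Why: Mitsunobu etherification by the only free hydroxyl of 17, a guaiacyl phenol, with SN2 inversion at the carbon α to the ester (R to S).

Step 16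
Reactants: 22 aryloxy ester
Product: 23 aldehyde [22 with CO2Me reduced to CHO; 8S in the outer chain]
Conditions: i-Bu2AlH (1.2 equiv), toluene/CH2Cl2, −78 °C; MeOH at −78 °C; aq. KNaC4H4O6 (potassium sodium tartrate); used crude the same day
Reagents that add atoms: none
Why: Partial ester reduction through the chelated aluminium hemiacetal as in step 6, with all silyl ethers inert to the hydride.

Step 17
Reactants: 23 aldehyde; 14 [4-(tert-butyldimethylsilyloxy)-3-methoxyphenyl]titanium triisopropoxide (2.5 equiv, fresh batch)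
Product: 24 carbinol [outer chain (7R,8S)-erythro with free C7 hydroxyl]
Conditions: 14 in THF, −78 °C; add 23 in THF, −78 → 0 °C; aq. NH4Cl
Reagents that add atoms: none
Why: The same organotitanium carbonyl addition as in step 10, where Felkin–Anh attack anti to the C8–OAr bond of the (8S)-aldehyde should give the (7R,8S) erythro carbinol without influence from the remote stereocentres.

Step 18
Reactants: 24 carbinol
Product: 25 CNP0316493.2
Conditions: TBAF (excess), THF, 0 °C → rt; AcOH quench
Reagents that add atoms: none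
Why: Global fluoride desilylation removes the three primary tert-butyldiphenylsilyl, two benzylic tert-butyldimethylsilyl and two aryl tert-butyldimethylsilyl groups without touching any stereocentre, the 8-O-4′ ethers and the furofuran being stable to fluoride at room temperature.

**Compound list**

1 | sinapyl alcohol | COc1cc(/C=C/CO)cc(OC)c1O | starting material
2 | β–β-linked bis(quinone methide) of sinapyl alcohol, racemic | COC1=CC(=C[C@H](CO)[C@@H](CO)C=C2C=C(OC)C(=O)C(OC)=C2)C=C(OC)C1=O | intermediate
3 | (±)-syringaresinol, racemate | COc1cc(cc(OC)c1O)[C@@H]1OC[C@@H]2[C@H]1CO[C@H]2c1cc(OC)c(O)c(OC)c1 | intermediate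
4 | (7R,7′R,8S,8′S)-syringaresinol | COc1cc(cc(OC)c1O)[C@@H]1OC[C@@H]2[C@H]1CO[C@H]2c1cc(OC)c(O)c(OC)c1 | intermediate
5 | L-serine | N[C@@H](CO)C(=O)O | starting material
6 | (S)-glyceric acid | O[C@@H](CO)C(=O)O | intermediate
7 | methyl (S)-2,3-dihydroxypropanoate | COC(=O)[C@@H](O)CO | intermediate
8 | methyl (S)-3-(tert-butyldiphenylsilyloxy)-2-hydroxypropanoate | COC(=O)[C@@H](O)CO[Si](c1ccccc1)(c1ccccc1)C(C)(C)C | intermediate
9 | bis-ester: syringaresinol 4,4′-bis-O-[(R)-1-methoxycarbonyl-2-(tert-butyldiphenylsilyloxy)ethyl] ether | COC(=O)[C@@H](CO[Si](c1ccccc1)(c1ccccc1)C(C)(C)C)Oc1c(OC)cc(cc1OC)[C@@H]1OC[C@@H]2[C@H]1CO[C@H]2c1cc(OC)c(O[C@H](CO[Si](c2ccccc2)(c2ccccc2)C(C)(C)C)C(=O)OC)c(OC)c1 | intermediate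
10 | bis-aldehyde: syringaresinol 4,4′-bis-O-[(R)-1-formyl-2-(tert-butyldiphenylsilyloxy)ethyl] ether | O=C[C@@H](CO[Si](c1ccccc1)(c1ccccc1)C(C)(C)C)Oc1c(OC)cc(cc1OC)[C@@H]1OC[C@@H]2[C@H]1CO[C@H]2c1cc(OC)c(O[C@H](CO[Si](c2ccccc2)(c2ccccc2)C(C)(C)C)C=O)c(OC)c1 | intermediate
11 | 4-bromo-2-methoxyphenol | COc1cc(Br)ccc1O | starting material
12 | (4-bromo-2-methoxyphenoxy)(tert-butyl)dimethylsilane | COc1cc(Br)ccc1O[Si](C)(C)C(C)(C)C | intermediate
13 | [4-(tert-butyldimethylsilyloxy)-3-methoxyphenyl]magnesium bromide | COc1cc([Mg]Br)ccc1O[Si](C)(C)C(C)(C)C | intermediate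
14 | [4-(tert-butyldimethylsilyloxy)-3-methoxyphenyl]titanium triisopropoxide | COc1cc(ccc1O[Si](C)(C)C(C)(C)C)[Ti](OC(C)C)(OC(C)C)OC(C)C | intermediate
15 | bis-carbinol, both chains (7S,8R)-erythro, aryl = 4-(tert-butyldimethylsilyloxy)-3-methoxyphenyl | COc1cc(ccc1O[Si](C)(C)C(C)(C)C)[C@H](O)[C@@H](CO[Si](c1ccccc1)(c1ccccc1)C(C)(C)C)Oc1c(OC)cc(cc1OC)[C@@H]1OC[C@@H]2[C@H]1CO[C@H]2c1cc(OC)c(O[C@H](CO[Si](c2ccccc2)(c2ccccc2)C(C)(C)C)[C@@H](O)c2ccc(O[Si](C)(C)C(C)(C)C)c(OC)c2)c(OC)c1 | intermediate
16 | bis(C7-O-tert-butyldimethylsilyl) ether of 15 | COc1cc(ccc1O[Si](C)(C)C(C)(C)C)[C@H](O[Si](C)(C)C(C)(C)C)[C@@H](CO[Si](c1ccccc1)(c1ccccc1)C(C)(C)C)Oc1c(OC)cc(cc1OC)[C@@H]1OC[C@@H]2[C@H]1CO[C@H]2c1cc(OC)c(O[C@H](CO[Si](c2ccccc2)(c2ccccc2)C(C)(C)C)[C@@H](O[Si](C)(C)C(C)(C)C)c2ccc(O[Si](C)(C)C(C)(C)C)c(OC)c2)c(OC)c1 | intermediate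
17 | monophenol: 16 with one guaiacyl oxygen free | COc1cc(ccc1O)[C@H](O[Si](C)(C)C(C)(C)C)[C@@H](CO[Si](c1ccccc1)(c1ccccc1)C(C)(C)C)Oc1c(OC)cc(cc1OC)[C@@H]1OC[C@@H]2[C@H]1CO[C@H]2c1cc(OC)c(O[C@H](CO[Si](c2ccccc2)(c2ccccc2)C(C)(C)C)[C@@H](O[Si](C)(C)C(C)(C)C)c2ccc(O[Si](C)(C)C(C)(C)C)c(OC)c2)c(OC)c1 | intermediate
18 | D-serine | N[C@H](CO)C(=O)O | starting material
19 | (R)-glyceric acid | O[C@H](CO)C(=O)O | intermediate
20 | methyl (R)-2,3-dihydroxypropanoate | COC(=O)[C@H](O)CO | intermediate
21 | methyl (R)-3-(tert-butyldiphenylsilyloxy)-2-hydroxypropanoate | COC(=O)[C@H](O)CO[Si](c1ccccc1)(c1ccccc1)C(C)(C)C | intermediate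
22 | aryloxy ester: 17 with the free guaiacyl oxygen carrying (S)-1-methoxycarbonyl-2-(tert-butyldiphenylsilyloxy)ethyl | COC(=O)[C@H](CO[Si](c1ccccc1)(c1ccccc1)C(C)(C)C)Oc1ccc(cc1OC)[C@H](O[Si](C)(C)C(C)(C)C)[C@@H](CO[Si](c1ccccc1)(c1ccccc1)C(C)(C)C)Oc1c(OC)cc(cc1OC)[C@@H]1OC[C@@H]2[C@H]1CO[C@H]2c1cc(OC)c(O[C@H](CO[Si](c2ccccc2)(c2ccccc2)C(C)(C)C)[C@@H](O[Si](C)(C)C(C)(C)C)c2ccc(O[Si](C)(C)C(C)(C)C)c(OC)c2)c(OC)c1 | intermediate
23 | aldehyde: 22 with CO2Me reduced to CHO | O=C[C@H](CO[Si](c1ccccc1)(c1ccccc1)C(C)(C)C)Oc1ccc(cc1OC)[C@H](O[Si](C)(C)C(C)(C)C)[C@@H](CO[Si](c1ccccc1)(c1ccccc1)C(C)(C)C)Oc1c(OC)cc(cc1OC)[C@@H]1OC[C@@H]2[C@H]1CO[C@H]2c1cc(OC)c(O[C@H](CO[Si](c2ccccc2)(c2ccccc2)C(C)(C)C)[C@@H](O[Si](C)(C)C(C)(C)C)c2ccc(O[Si](C)(C)C(C)(C)C)c(OC)c2)c(OC)c1 | intermediate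
24 | carbinol: outer chain (7R,8S)-erythro with free C7 hydroxyl, all other hydroxyls silylated | COc1cc(ccc1O[Si](C)(C)C(C)(C)C)[C@@H](O)[C@H](CO[Si](c1ccccc1)(c1ccccc1)C(C)(C)C)Oc1ccc(cc1OC)[C@H](O[Si](C)(C)C(C)(C)C)[C@@H](CO[Si](c1ccccc1)(c1ccccc1)C(C)(C)C)Oc1c(OC)cc(cc1OC)[C@@H]1OC[C@@H]2[C@H]1CO[C@H]2c1cc(OC)c(O[C@H](CO[Si](c2ccccc2)(c2ccccc2)C(C)(C)C)[C@@H](O[Si](C)(C)C(C)(C)C)c2ccc(O[Si](C)(C)C(C)(C)C)c(OC)c2)c(OC)c1 | intermediate
25 | CNP0316493.2: (7R,7′R,8S,8′S)-syringaresinol 4,4′-bis-O-[(7S,8R)-guaiacylglycerol-8-yl] ether, one guaiacyl O4 carrying a further (7R,8S)-guaiacylglycerol-8-yl unit | COc1cc([C@@H](O)[C@H](CO)Oc2ccc([C@H](O)[C@@H](CO)Oc3c(OC)cc([C@@H]4OC[C@@H]5[C@H]4CO[C@H]5c4cc(OC)c(O[C@H](CO)[C@@H](O)c5ccc(O)c(OC)c5)c(OC)c4)cc3OC)cc2OC)ccc1O | target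

**Count and risks**

Total step count: 18.
Longest linear sequence: 11 steps (steps 1, 2, 5, 6, 10, 11, 12, 15, 16, 17, 18, from sinapyl alcohol).

Steps most likely to fail:

1. Step 10. The risk is poor facial selectivity at one or both aldehydes through partial chelation control, which would leave C7 epimers that lower the share of the bis-erythro product. The fallback sets out from the C7-epimer mixture of 15 and no longer relies on the addition for C7. Both carbinols are oxidised with Dess–Martin periodinane (NaHCO3, CH2Cl2, 0 °C) to the bis(aryl ketone) F1. F1 is then reduced with Zn(BH4)2 in Et2O at −30 °C. Here zinc should bridge the ketone oxygen and the C8 aryloxy oxygen, and hydride enters from the face opposite the CH2OTBDPS group, which for a ketone gives the anti (erythro) alcohol. The fallback comes back to the route at 15.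

2. Step 5. The risk is slow SN2 attack by the hindered 2,6-dimethoxyphenols, so that the activated alcohol is diverted to hydrazide alkylation or elimination and the second etherification stays incomplete. The fallback sets out from 8 and replaces in-flask activation by a preformed leaving group. Tf2O and 2,6-lutidine in CH2Cl2 at −78 °C give methyl (S)-3-(tert-butyldiphenylsilyloxy)-2-(trifluoromethylsulfonyloxy)propanoate F2. F2 is displaced by the bis-phenoxide of 4 (K2CO3, MeCN, 0 °C) with inversion. The fallback comes back to the route at 9.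

3. Step 12. The risk is lack of discrimination: the desilylation may run on to the bisphenol or begin to attack alkyl silyl ethers, leaving little monophenol. The fallback sets out from 16 and moves the desymmetrisation to the ether-forming step. Both aryl silyl groups are removed (KHF2, MeOH, rt) to give the bisphenol F3. F3 is etherified under Mitsunobu conditions with 21 as the limiting component (0.7 equiv, PPh3, DIAD, THF) to the mono-ether phenol F4, and unreacted F3 is recovered. The remaining phenol of F4 is silylated (TBSCl, imidazole, DMF). The fallback comes back to the route at 22.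

Further compounds
F1 | step 10 | bis(aryl ketone): 15 with both C7 carbinols oxidised to C=O | COc1cc(ccc1O[Si](C)(C)C(C)(C)C)C(=O)[C@@H](CO[Si](c1ccccc1)(c1ccccc1)C(C)(C)C)Oc1c(OC)cc(cc1OC)[C@@H]1OC[C@@H]2[C@H]1CO[C@H]2c1cc(OC)c(O[C@H](CO[Si](c2ccccc2)(c2ccccc2)C(C)(C)C)C(=O)c2ccc(O[Si](C)(C)C(C)(C)C)c(OC)c2)c(OC)c1
F2 | step 5 | methyl (S)-3-(tert-butyldiphenylsilyloxy)-2-(trifluoromethylsulfonyloxy)propanoate | COC(=O)[C@@H](OS(=O)(=O)C(F)(F)F)CO[Si](c1ccccc1)(c1ccccc1)C(C)(C)C
F3 | step 12 | bisphenol: 16 with both guaiacyl oxygens free | COc1cc(ccc1O)[C@H](O[Si](C)(C)C(C)(C)C)[C@@H](CO[Si](c1ccccc1)(c1ccccc1)C(C)(C)C)Oc1c(OC)cc(cc1OC)[C@@H]1OC[C@@H]2[C@H]1CO[C@H]2c1cc(OC)c(O[C@H](CO[Si](c2ccccc2)(c2ccccc2)C(C)(C)C)[C@@H](O[Si](C)(C)C(C)(C)C)c2ccc(O)c(OC)c2)c(OC)c1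
F4 | step 12 | mono-ether phenol: 22 with the remaining guaiacyl oxygen free | COC(=O)[C@H](CO[Si](c1ccccc1)(c1ccccc1)C(C)(C)C)Oc1ccc(cc1OC)[C@H](O[Si](C)(C)C(C)(C)C)[C@@H](CO[Si](c1ccccc1)(c1ccccc1)C(C)(C)C)Oc1c(OC)cc(cc1OC)[C@@H]1OC[C@@H]2[C@H]1CO[C@H]2c1cc(OC)c(O[C@H](CO[Si](c2ccccc2)(c2ccccc2)C(C)(C)C)[C@@H](O[Si](C)(C)C(C)(C)C)c2ccc(O)c(OC)c2)c(OC)c1
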